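## Structural features

The target is a flavanone. Its chroman-4-one core (aromatic ring A, dihydropyranone ring C) carries hydroxyls at C5 and C7 and a 3-hydroxy-3-methylbutyl chain at C8, and is joined through C2 to ring B. Ring B has a free hydroxyl at C2' and is fused through C4'–O and C5' to a 2,2-dimethyl-2H-pyran (ring D), so ring D lies linear, para to the C2' oxygen, and not angular at C3'. C2 is the only stereocentre (S). It is benzylic to an electron-rich ring, β to the C4 carbonyl and bonded to the O1 aryloxide, so base can erase it through the enolate and the 2'-hydroxychalcone, or through loss of O1 from a 2'- or 4'-phenoxide. The tertiary alcohol sits ortho to the C7 oxygen and under acid would close onto it or lose water, and the cis-styrene bond of ring D forbids late hydrogenation, strong acid and oxidants. The real difficulty is regiochemical: the chain must sit at C8 and not C6, ring D at C5' and not C3', and four hydroxyls of different kinds must be unmasked without acid, base or hydrogen. The key step uses the fact that the C4' oxygen has two free ortho carbons: C5'–H is para to the C2' oxygen and open, whereas C3'–H lies between two oxygens and can be walled off by a bulky C2' silyl ether.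

## Logic of the disconnections

**22 from 21.** The three aryl O–Si bonds (O5, O7, O2') are cut last. Fluoride is the only reagent class that spares the ring D alkene, the tertiary alcohol and C2 at the same time. The gain is that every earlier step handles a fully masked polyphenol. The demand is a buffered fluoride source, so that no phenoxide ortho or para to C1' lives long enough to expel O1.

**21 from 17 (key cut).** Ring D is opened at C5'–CH= and at O–C(CH3)2, and its five carbons are hung on the C4' oxygen as a 1,1-dimethylpropargyl ether. Ring D then costs one reagent-free thermal isomerisation. The demand is that the shift goes to C5' and not C3'. For that reason 17 carries triisopropylsilyl, not a smaller silyl group, on the C2' oxygen, has no chelating hydroxyl or carbonyl on ring B, and is heated in a neutral hydrocarbon.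

**17 from 15 and 16.** The O4'–C(CH3)2 bond is cut. All five ring D carbons come from 16 and only one phenol is free in 15, so there is no site selection to solve. The demand is severe in one respect: this is the only step with a phenoxide para to C1' on a flavanone, so it must be cold, short and copper-catalysed. The silyl ethers must also resist an amidine base, a second reason for triisopropylsilyl.

**15 from 14.** The O–CH2Ph bond is cut. Benzyl is the one group removable under neutral conditions while three silyl ethers stay. It must go before ring D exists, because the ring D alkene would not survive hydrogen. The demand is that no alkene is present in 14, so the side chain must already be hydrated.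

**14 from 7 and 13.** The C2–C1' bond is cut. This is the most convergent cut, joining two halves of similar size and creating C2 in the same event. The demand is catalyst-controlled face selection on a C2-unsubstituted chromone by an electron-rich, ortho-substituted aryl group, without added base so that the enolate does not open ring C.

**13 from 10, 9 and 8.** The C–B bond is traced to C–Br, and the O–Si and O–CH2Ph bonds to the two hydroxyls of 8. The bromine and both oxygens of 8 already stand in the required 1,2,4 pattern, so ring B needs no skeletal bond. The demands are monobenzylation at the hydroxyl remote from bromine, and halogen–metal exchange without silyl migration from oxygen to carbon.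

**7 from 5 through 6.** The O1–C2 and C2–C3 bonds are cut, and C2 comes from a formamide acetal. Only one hydroxyl of 5 is free, so the chain is forced to C8. The demand is ring closure under acid mild enough for the tertiary alcohol.

**5 from 4, 3, 1 and 2.** The tertiary C–O bond (hydration), two O–Si bonds and the aryl–CH2 bond are cut. 1 is symmetric, so mono-C-prenylation gives a single regioisomer. Hydration comes after silylation so that the oxygen ortho to the chain that later becomes O7 is already masked and cannot close onto the chain as a chroman. The demands are silylation that tells the two chelated hydroxyls apart, and Markovnikov hydration without acid.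

## Other disconnections considered

**Alternative 1:** The cut removes C4a–C5 and C8–C8a, so ring A is the last ring made. The forward step is a Diels–Alder addition of (2S)-sulfinyl dihydropyranone A1 to the 4-substituted 1-methoxy-1,3-bis(trimethylsilyloxy)diene A2. Loss of sulfenic acid and of methanol then aromatises the adduct to flavanone A3.
- In its favour: the pattern of ring A (5-OH, 7-OH, chain at C8) is written into A2, because the nucleophilic, chain-bearing diene terminus must join C8a, the β-carbon of the vinylogous ester. On this point it is better than the chosen plan, whose step 2 must tell two chelated hydroxyls apart. O5 and O7 also emerge unprotected.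
- Against it: C2 must be set before the key step and then survive sulfenylation, oxidation and heating in a β-aryloxy ketone that can open by elimination. The chain-bearing diene terminus is hindered and such dienes hydrolyse easily. The C2' allyl ether can undergo its own Claisen shift during the heating. A1 must already contain ring D in the linear mode, so that regiochemical problem is only moved to an earlier stage.
- Comparison: both key steps are neutral pericyclic cascades, which is an equal point. In step count the alternative should be equal or somewhat longer (about five steps to A1, three to A2, the key step, and two deprotections to 22).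

**Alternative 2:** The cut is C3=C4. The forward step is ring-closing metathesis of diene A4, in which a vinyl group on C2 and a 1-ethoxyvinyl group on C4a are joined by the second-generation Grubbs catalyst RuCl2(=CHPh)(PCy3)(H2IMes) with loss of ethylene, giving 4-ethoxy-2H-chromene A5.
- In its favour: ring C closes under neutral conditions, and no enolisable ketone stands next to C2 until the end. In neutrality of the key step it is the equal of the chosen plan. C2 could be set in an open-chain ether by a branched-selective asymmetric allylic etherification.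
- Against it: the ether carbon of A4 is both benzylic and allylic, so ionisation and an aromatic Claisen shift threaten its configuration. The 1-ethoxyvinyl group sits on a ring carbon flanked on both sides, and enol ethers turn the ruthenium alkylidene into a sluggish alkoxycarbene. The ring D alkene is a further metathesis site. After A5, acid is needed twice (enol ether hydrolysis and three methoxymethyl ethers), exactly the conditions under which the tertiary alcohol closes onto O7 or eliminates. Ring D again has to be made linear beforehand.
- Comparison: structurally it solves nothing that the chosen plan leaves open. The step count should be similar, but with two acidic end operations in place of one buffered fluoride step.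

**Alternative 3:** The cuts are C3–C4 and O1–C2. In the forward step, salicylaldehyde A6, activated by trimethyl orthoformate and a confined chiral phosphoric acid, combines with ortho-hydroxystyrene A7 in an oxa-(4+2) addition to give the 2,4-cis-4-methoxyflavan A8.
- In its favour: this is the most convergent plan. Two bonds, ring C and C2 arise in one catalytic step from two fragments of equal weight, and no base-sensitive flavanone exists until late. In convergence it is better than the chosen plan.
- Against it: A8 has the wrong oxidation level at C4. The methoxy group must be exchanged for a carbonyl by hydrolysis and oxidation, in the presence of a free 2'-phenol, the ring D alkene and the tertiary alcohol. The C4 stereocentre is made only to be destroyed. A7 is an electron-rich hydroxystyrene that the acid catalyst can protonate and oligomerise, and it must already contain linear ring D. Two allyl ethers then remain for Pd(PPh3)4, a zerovalent palladium step.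
- Comparison: mechanistically it depends on catalyst control of a cationic intermediate, against a reagent-free thermal cascade in the chosen plan. The short fragment count is offset by three or four steps after the key step, so overall step economy should be about equal.

Key step: step 11

Assumption: the (S)-configured biaryl bisphosphine is taken to deliver the aryl group to the chromone face that gives 2S, the same spatial sense as (S)-BINAP–rhodium complexes show with 2-cyclohexenone (O1 in the place of C4); if a trial addition shows the opposite sense, the (R)-ligand is used.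

## Route

Step 1
Reactants: 1 2,4,6-trihydroxyacetophenone; 2 1-bromo-3-methylbut-2-ene
Product: 3 1-[2,4,6-trihydroxy-3-(3-methylbut-2-en-1-yl)phenyl]ethan-1-one
Conditions: 10% aq KOH, 2 (1.0 equiv, slow addition), 0 °C → rt
Reagents that add atoms: none
Why: C-prenylation of a phloroglucinol-type phenolate; in water the soft ring carbon of the ambident anion should be alkylated in preference to oxygen. 1 is symmetric, so mono-alkylation gives one regioisomer, and limiting 2 holds back the bis-prenyl product.

Step 2
Reactants: 3 1-[2,4,6-trihydroxy-3-(3-methylbut-2-en-1-yl)phenyl]ethan-1-one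
Product: 4 1-[2-hydroxy-3-(3-methylbut-2-en-1-yl)-4,6-bis(triisopropylsilyloxy)phenyl]ethan-1-one
Conditions: TIPSOTf (2.1 equiv), 2,6-lutidine, CH2Cl2, –40 → 0 °C
Reagents that add atoms: triisopropylsilyl trifluoromethanesulfonate, CC(C)[Si](OS(=O)(=O)C(F)(F)F)(C(C)C)C(C)C
Why: Phenol silylation with a silyl triflate; the unchelated 4-OH should react first, then the chelated 6-OH, which has only hydrogen as its ring neighbour. The 2-OH is buried between the acetyl and prenyl groups and should remain as the chelated phenol that later becomes O1; lutidine keeps the medium non-acidic for the alkene.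

Step 3
Reactants: 4 1-[2-hydroxy-3-(3-methylbut-2-en-1-yl)-4,6-bis(triisopropylsilyloxy)phenyl]ethan-1-one
Product: 5 1-[2-hydroxy-3-(3-hydroxy-3-methylbutyl)-4,6-bis(triisopropylsilyloxy)phenyl]ethan-1-one
Conditions: Co(acac)2 (20 mol%), PhSiH3, O2 (1 atm), THF, rt
Reagents that add atoms: dioxygen, O=O
Why: Mukaiyama hydration; hydrogen-atom transfer from a cobalt hydride to the trisubstituted alkene gives the tertiary radical, which is captured by O2 and reduced to the Markovnikov alcohol. The conditions are neutral, so the free ortho-phenol cannot add to the chain as it would under acid or mercury salts.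

Step 4
Reactants: 5 1-[2-hydroxy-3-(3-hydroxy-3-methylbutyl)-4,6-bis(triisopropylsilyloxy)phenyl]ethan-1-one
Product: 7 8-(3-hydroxy-3-methylbutyl)-5,7-bis(triisopropylsilyloxy)-4H-chromen-4-one, via enaminone 6 (not isolated)
Conditions: Me2NCH(OMe)2, toluene, 90 °C; then 1 M aq HCl, CH2Cl2, rt
Reagents that add atoms: N,N-dimethylformamide dimethyl acetal, COC(OC)N(C)C
Why: Enaminone route to chromones; the methyl ketone condenses with the formamide acetal to 6, and acid then promotes 6-endo addition of the only free phenol and loss of dimethylamine. Because O6 is silylated, closure can use only the hydroxyl next to the chain, which fixes the chain at C8; dilute acid at room temperature should leave the tertiary alcohol and the aryl silyl ethers alone.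

Step 5
Reactants: 8 4-bromoresorcinol
Product: 9 5-(benzyloxy)-2-bromophenol
Conditions: BnBr (1.0 equiv), K2CO3, acetone, rt
Reagents that add atoms: benzyl bromide, BrCc1ccccc1
Why: Williamson mono-etherification; the hydroxyl para to bromine is the less hindered one and is not hydrogen-bonded to the halogen, so it should be benzylated first.

Step 6
Reactants: 9 5-(benzyloxy)-2-bromophenol
Product: 10 [5-(benzyloxy)-2-bromophenoxy]tri(propan-2-yl)silane
Conditions: TIPSCl, imidazole, DMF, rt
Reagents that add atoms: chlorotriisopropylsilane, CC(C)[Si](Cl)(C(C)C)C(C)C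
Why: Standard imidazole-mediated silylation of the single remaining phenol; triisopropylsilyl is chosen because it migrates from oxygen to an ortho carbanion far more slowly than smaller silyl groups and later shields C3'.

Step 7
Reactants: 10 [5-(benzyloxy)-2-bromophenoxy]tri(propan-2-yl)silane
Product: 13 [4-(benzyloxy)-2-(triisopropylsilyloxy)phenyl]boronic acid, via aryllithium 11 (not isolated), via lithium triisopropoxy arylborate 12 (not isolated)
Conditions: B(OiPr)3, then n-BuLi, THF/toluene, –78 °C; then 1 M aq HCl to pH 5, 0 °C
Reagents that add atoms: triisopropyl borate, CC(C)OB(OC(C)C)OC(C)C; water, O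
Why: Bromine–lithium exchange with in situ borate capture; 11 is trapped as 12 as soon as it forms, which leaves no time for a retro-Brook shift, and mild hydrolysis gives the boronic acid.

Step 8
Reactants: 7 8-(3-hydroxy-3-methylbutyl)-5,7-bis(triisopropylsilyloxy)-4H-chromen-4-one; 13 [4-(benzyloxy)-2-(triisopropylsilyloxy)phenyl]boronic acid
Product: 14 (2S)-2-[4-(benzyloxy)-2-(triisopropylsilyloxy)phenyl]-8-(3-hydroxy-3-methylbutyl)-5,7-bis(triisopropylsilyloxy)chroman-4-one
Conditions: 13 (2.5 equiv), [Rh(OH)(cod)]2 (3 mol%), (S)-6,6'-dimethoxy-2,2'-bis[bis(3,4,5-trifluorophenyl)phosphino]biphenyl (7 mol%), toluene/H2O 10:1, 40 °C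
Reagents that add atoms: none
Why: Rhodium-catalysed asymmetric 1,4-addition of an arylboronic acid to a chromone (Hayashi–Miyaura reaction); transmetalation gives an aryl–rhodium species that adds across C2=C3, and water protonates the rhodium enolate. The C2 stereocentre is set in the insertion step by the chiral bisphosphine, whose electron-poor aryl groups speed insertion into the deactivated enone. The hydroxo precatalyst needs no added base, so the enolate should be protonated before it can open ring C.

Step 9
Reactants: 14 (2S)-2-[4-(benzyloxy)-2-(triisopropylsilyloxy)phenyl]-8-(3-hydroxy-3-methylbutyl)-5,7-bis(triisopropylsilyloxy)chroman-4-one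
Product: 15 (2S)-2-[4-hydroxy-2-(triisopropylsilyloxy)phenyl]-8-(3-hydroxy-3-methylbutyl)-5,7-bis(triisopropylsilyloxy)chroman-4-one
Conditions: H2 (1 atm), 10% Pd/C, EtOAc, rt
Reagents that add atoms: none
Why: Hydrogenolysis of the benzyl ether under neutral conditions; no alkene is present at this stage, and the aryl ketone, the silyl ethers and the cyclic benzylic C2–O1 bond should be inert at one atmosphere.

Step 10
Reactants: 15 (2S)-2-[4-hydroxy-2-(triisopropylsilyloxy)phenyl]-8-(3-hydroxy-3-methylbutyl)-5,7-bis(triisopropylsilyloxy)chroman-4-one; 16 3-chloro-3-methylbut-1-yne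
Product: 17 (2S)-8-(3-hydroxy-3-methylbutyl)-2-{4-[(2-methylbut-3-yn-2-yl)oxy]-2-(triisopropylsilyloxy)phenyl}-5,7-bis(triisopropylsilyloxy)chroman-4-one
Conditions: 16 (1.5 equiv), CuCl2·2H2O (1 mol%), DBU (1.3 equiv), MeCN, –5 → 0 °C
Reagents that add atoms: none
Why: Copper-catalysed propargylic etherification of a phenol with a tertiary propargylic chloride; a copper acetylide ionises to a reactive allenylidene-type electrophile that is captured by the phenoxide at the tertiary carbon. The low temperature and the fast copper pathway are meant to consume the 4'-phenoxide before it can open ring C; the tertiary alcohol is far less acidic and should not compete.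

Step 11
Reactants: 17 (2S)-8-(3-hydroxy-3-methylbutyl)-2-{4-[(2-methylbut-3-yn-2-yl)oxy]-2-(triisopropylsilyloxy)phenyl}-5,7-bis(triisopropylsilyloxy)chroman-4-one
Product: 21 (2S)-2-[2,2-dimethyl-7-(triisopropylsilyloxy)-2H-chromen-6-yl]-8-(3-hydroxy-3-methylbutyl)-5,7-bis(triisopropylsilyloxy)chroman-4-one, via allenyl cyclohexadienone 18 (not isolated), via ortho-allenylphenol 19 (not isolated), via ortho-quinone methide 20 (not isolated)
Conditions: o-xylene (degassed, dilute), 140 °C, sealed tube
Reagents that add atoms: none
Why: This is the aromatic propargyl Claisen cascade, the standard thermal route from aryl 1,1-dimethylpropargyl ethers to 2,2-dimethyl-2H-chromenes. A concerted (3,3) shift through a six-membered transition state breaks O–C(CH3)2 and joins the alkyne terminus to C5', giving dienone 18, which enolises to phenol 19. A 1,5-hydrogen shift from the phenolic O–H to the central allene carbon gives the (Z)-ortho-quinone methide 20, and a thermally allowed disrotatory oxa-6π electrocyclisation re-forms O–C(CH3)2, closes the six-membered ring D and restores the aromaticity of ring B. No stereocentre is created, and C2 is a spectator because the medium is neutral and aprotic and no phenoxide is present at any point. The selectivity required is C5' over C3': C5' is para to the C2' oxygen donor, the electronically favoured site of a meta-alkoxy aryl ether when no chelated carbonyl fixes the ring bonds, and C3' is shielded by the triisopropylsilyl group, which the C1' substituent pushes toward C3'. The gem-dimethyl group lowers the temperature needed to about 140 °C, where aryl silyl ethers and the tertiary alcohol should be inert and the propargyl ether is the only group with a sigmatropic pathway.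

Step 12
Reactants: 21 (2S)-2-[2,2-dimethyl-7-(triisopropylsilyloxy)-2H-chromen-6-yl]-8-(3-hydroxy-3-methylbutyl)-5,7-bis(triisopropylsilyloxy)chroman-4-one
Product: 22 (2S)-5,7-dihydroxy-2-(7-hydroxy-2,2-dimethyl-2H-chromen-6-yl)-8-(3-hydroxy-3-methylbutyl)chroman-4-one
Conditions: HF·pyridine, pyridine, THF, 0 °C → rt
Reagents that add atoms: none
Why: Fluoride cleavage of three aryl silyl ethers; the pyridine-buffered reagent is weakly acidic, so no phenoxide forms and C2 is not endangered, while the acidity is too low to ionise the tertiary alcohol or protonate the ring D alkene.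

## Compound list

1 | 2,4,6-trihydroxyacetophenone | CC(=O)c1c(O)cc(O)cc1O | starting material
2 | 1-bromo-3-methylbut-2-ene | CC(C)=CCBr | starting material
3 | 1-[2,4,6-trihydroxy-3-(3-methylbut-2-en-1-yl)phenyl]ethan-1-one | CC(=O)c1c(O)cc(O)c(CC=C(C)C)c1O | intermediate
4 | 1-[2-hydroxy-3-(3-methylbut-2-en-1-yl)-4,6-bis(triisopropylsilyloxy)phenyl]ethan-1-one | CC(=O)c1c(O[Si](C(C)C)(C(C)C)C(C)C)cc(O[Si](C(C)C)(C(C)C)C(C)C)c(CC=C(C)C)c1O | intermediate
5 | 1-[2-hydroxy-3-(3-hydroxy-3-methylbutyl)-4,6-bis(triisopropylsilyloxy)phenyl]ethan-1-one | CC(=O)c1c(O[Si](C(C)C)(C(C)C)C(C)C)cc(O[Si](C(C)C)(C(C)C)C(C)C)c(CCC(C)(C)O)c1O | intermediate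
6 | (E)-3-(dimethylamino)-1-[2-hydroxy-3-(3-hydroxy-3-methylbutyl)-4,6-bis(triisopropylsilyloxy)phenyl]prop-2-en-1-one (not isolated) | CN(C)/C=C/C(=O)c1c(O[Si](C(C)C)(C(C)C)C(C)C)cc(O[Si](C(C)C)(C(C)C)C(C)C)c(CCC(C)(C)O)c1O | intermediate
7 | 8-(3-hydroxy-3-methylbutyl)-5,7-bis(triisopropylsilyloxy)-4H-chromen-4-one | CC(C)(O)CCc1c(O[Si](C(C)C)(C(C)C)C(C)C)cc(O[Si](C(C)C)(C(C)C)C(C)C)c2c1OC=CC2=O | intermediate
8 | 4-bromoresorcinol | Oc1ccc(Br)c(O)c1 | starting material
9 | 5-(benzyloxy)-2-bromophenol | Oc1cc(OCc2ccccc2)ccc1Br | intermediate
10 | [5-(benzyloxy)-2-bromophenoxy]tri(propan-2-yl)silane | CC(C)[Si](Oc1cc(OCc2ccccc2)ccc1Br)(C(C)C)C(C)C | intermediate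
11 | [4-(benzyloxy)-2-(triisopropylsilyloxy)phenyl]lithium (not isolated) | [Li]c1ccc(OCc2ccccc2)cc1O[Si](C(C)C)(C(C)C)C(C)C | intermediate
12 | lithium [4-(benzyloxy)-2-(triisopropylsilyloxy)phenyl]tri(propan-2-yloxy)borate (not isolated) | [Li+].CC(C)O[B-](OC(C)C)(OC(C)C)c1ccc(OCc2ccccc2)cc1O[Si](C(C)C)(C(C)C)C(C)C | intermediate
13 | [4-(benzyloxy)-2-(triisopropylsilyloxy)phenyl]boronic acid | OB(O)c1ccc(OCc2ccccc2)cc1O[Si](C(C)C)(C(C)C)C(C)C | intermediate
14 | (2S)-2-[4-(benzyloxy)-2-(triisopropylsilyloxy)phenyl]-8-(3-hydroxy-3-methylbutyl)-5,7-bis(triisopropylsilyloxy)chroman-4-one | CC(C)(O)CCc1c(O[Si](C(C)C)(C(C)C)C(C)C)cc(O[Si](C(C)C)(C(C)C)C(C)C)c2c1O[C@H](c1ccc(OCc3ccccc3)cc1O[Si](C(C)C)(C(C)C)C(C)C)CC2=O | intermediate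
15 | (2S)-2-[4-hydroxy-2-(triisopropylsilyloxy)phenyl]-8-(3-hydroxy-3-methylbutyl)-5,7-bis(triisopropylsilyloxy)chroman-4-one | CC(C)(O)CCc1c(O[Si](C(C)C)(C(C)C)C(C)C)cc(O[Si](C(C)C)(C(C)C)C(C)C)c2c1O[C@H](c1ccc(O)cc1O[Si](C(C)C)(C(C)C)C(C)C)CC2=O | intermediate
16 | 3-chloro-3-methylbut-1-yne | CC(C)(Cl)C#C | starting material
17 | (2S)-8-(3-hydroxy-3-methylbutyl)-2-{4-[(2-methylbut-3-yn-2-yl)oxy]-2-(triisopropylsilyloxy)phenyl}-5,7-bis(triisopropylsilyloxy)chroman-4-one | CC(C)(O)CCc1c(O[Si](C(C)C)(C(C)C)C(C)C)cc(O[Si](C(C)C)(C(C)C)C(C)C)c2c1O[C@H](c1ccc(OC(C)(C)C#C)cc1O[Si](C(C)C)(C(C)C)C(C)C)CC2=O | intermediate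
18 | (2S)-8-(3-hydroxy-3-methylbutyl)-2-[3-(3-methylbuta-1,2-dien-1-yl)-4-oxo-6-(triisopropylsilyloxy)cyclohexa-1,5-dien-1-yl]-5,7-bis(triisopropylsilyloxy)chroman-4-one (C5' sp3, either configuration; not isolated) | CC(C)(O)CCc1c(O[Si](C(C)C)(C(C)C)C(C)C)cc(O[Si](C(C)C)(C(C)C)C(C)C)c2c1O[C@H](C1=CC(C=C=C(C)C)C(=O)C=C1O[Si](C(C)C)(C(C)C)C(C)C)CC2=O | intermediate
19 | (2S)-2-[4-hydroxy-5-(3-methylbuta-1,2-dien-1-yl)-2-(triisopropylsilyloxy)phenyl]-8-(3-hydroxy-3-methylbutyl)-5,7-bis(triisopropylsilyloxy)chroman-4-one (not isolated) | CC(C)(O)CCc1c(O[Si](C(C)C)(C(C)C)C(C)C)cc(O[Si](C(C)C)(C(C)C)C(C)C)c2c1O[C@H](c1cc(C=C=C(C)C)c(O)cc1O[Si](C(C)C)(C(C)C)C(C)C)CC2=O | intermediate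
20 | (2S)-8-(3-hydroxy-3-methylbutyl)-2-[(3Z)-3-(3-methylbut-2-en-1-ylidene)-4-oxo-6-(triisopropylsilyloxy)cyclohexa-1,5-dien-1-yl]-5,7-bis(triisopropylsilyloxy)chroman-4-one (not isolated) | CC(C)(O)CCc1c(O[Si](C(C)C)(C(C)C)C(C)C)cc(O[Si](C(C)C)(C(C)C)C(C)C)c2c1O[C@H](C1=C/C(=C/C=C(C)C)C(=O)C=C1O[Si](C(C)C)(C(C)C)C(C)C)CC2=O | intermediate
21 | (2S)-2-[2,2-dimethyl-7-(triisopropylsilyloxy)-2H-chromen-6-yl]-8-(3-hydroxy-3-methylbutyl)-5,7-bis(triisopropylsilyloxy)chroman-4-one | CC(C)(O)CCc1c(O[Si](C(C)C)(C(C)C)C(C)C)cc(O[Si](C(C)C)(C(C)C)C(C)C)c2c1O[C@H](c1cc3c(cc1O[Si](C(C)C)(C(C)C)C(C)C)OC(C)(C)C=C3)CC2=O | intermediate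
22 | (2S)-5,7-dihydroxy-2-(7-hydroxy-2,2-dimethyl-2H-chromen-6-yl)-8-(3-hydroxy-3-methylbutyl)chroman-4-one | CC(C)(O)CCc1c(O)cc(O)c2c1O[C@H](c1cc3c(cc1O)OC(C)(C)C=C3)CC2=O | target

## Step count and least certain steps

Total step count: 12. Longest linear sequence: 9 (steps 1–4 and 8–12); the ring B branch (steps 5–7) joins at step 8.

**Step 11 (key step).** The sigmatropic shift may go in part to C3', because that carbon lies between two oxygens and is the most electron-rich ortho site, and the silyl group offers only a steric bias. Thermal loss of the C2' silyl group would remove even that bias. Fallback (ring D made before the fragments are joined, so regioisomers are separated and assigned on a cheap bromoarene):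
- 4-bromoresorcinol 8 is alkylated with 16 (CuCl2·2H2O, DBU, MeCN, 0 °C) at the hydroxyl remote from bromine, as in step 5, giving 2-bromo-5-[(2-methylbut-3-yn-2-yl)oxy]phenol F1.
- Silylation as in step 6 gives [2-bromo-5-[(2-methylbut-3-yn-2-yl)oxy]phenoxy]tri(propan-2-yl)silane F2.
- Heating in o-xylene should give 6-bromo-2,2-dimethyl-7-(triisopropylsilyloxy)-2H-chromene F3.
- Bromine–lithium exchange and borylation as in step 7 give [2,2-dimethyl-7-(triisopropylsilyloxy)-2H-chromen-6-yl]boronic acid F4.
- F4 is added to chromone 7 under the conditions of step 8.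

The detour sets out from 8 and returns at 21; steps 5–7, 9 and 10 fall away.

**Step 8.** Insertion of the electron-rich, 5,7-dioxygenated chromone into the hindered ortho-silyloxy aryl–rhodium bond may be slower than hydrolytic loss of boron from the electron-rich boronic acid. Opening of the rhodium enolate to a chalcone followed by a second arylation is the other drain. Fallback (ring C closed by oxa-Michael addition, configuration by resolution):
- Aryllithium 11 is quenched with N,N-dimethylformamide to give 4-(benzyloxy)-2-(triisopropylsilyloxy)benzaldehyde F5.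
- Amine-mediated condensation of F5 with acetophenone 5 (pyrrolidine, EtOH, 50 °C) gives (E)-3-[4-(benzyloxy)-2-(triisopropylsilyloxy)phenyl]-1-[2-hydroxy-3-(3-hydroxy-3-methylbutyl)-4,6-bis(triisopropylsilyloxy)phenyl]prop-2-en-1-one F6.
- F6 closes in the same flask to racemic 2-[4-(benzyloxy)-2-(triisopropylsilyloxy)phenyl]-8-(3-hydroxy-3-methylbutyl)-5,7-bis(triisopropylsilyloxy)chroman-4-one F7.
- Preparative chromatography on a polysaccharide chiral stationary phase then gives the 2S enantiomer.

The detour sets out from 5 and 11 and returns at 14.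

**Step 10.** Deprotonation by DBU creates a 4'-phenoxide that can expel O1 (para-quinone methide or chalcone pathway) and reclose without facial control, eroding the configuration at C2. Transfer of a silyl group to the phenoxide is a second risk. Fallback (no phenoxide at all, ring D closed by a different reaction): phenol 15 is condensed with 3-methylbut-2-enal in the presence of phenylboronic acid and propanoic acid in toluene at reflux with removal of water. The aryl boronate delivers the aldehyde to the open ortho carbon C5', the resulting benzodioxaborin fragments to the same ortho-quinone methide as 20, and electrocyclisation closes ring D. The detour sets out from 15 and returns at 21, replaces steps 10 and 11, and makes no compound outside the list (F0).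

**Step 2.** The silylation may fail to tell the two chelated hydroxyls apart, or may run on to the tris-silyl ether. The first would send the chain to C6 of the chromone, and the second would leave no hydroxyl for ring closure. Fallback (silylate while the two ortho hydroxyls are still equivalent, then bring in the chain by cross-coupling):
- 1 is bis-silylated (TIPSOTf, 2,6-lutidine) to 1-[2-hydroxy-4,6-bis(triisopropylsilyloxy)phenyl]ethan-1-one F8.
- N-iodosuccinimide in CH2Cl2 should iodinate the one ring position not flanked by two silyloxy groups, giving 1-[2-hydroxy-3-iodo-4,6-bis(triisopropylsilyloxy)phenyl]ethan-1-one F9.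
- Sonogashira coupling with 2-methylbut-3-yn-2-ol (PdCl2(PPh3)2, CuI, Et3N, rt) gives 1-[2-hydroxy-3-(3-hydroxy-3-methylbut-1-yn-1-yl)-4,6-bis(triisopropylsilyloxy)phenyl]ethan-1-one F10.
- Hydrogenation (H2, 10% Pd/C, EtOAc) saturates the alkyne.

The detour sets out from 1 and returns at 5; it also bypasses steps 1 and 3.

## Further compounds

F1 | step 11 | 2-bromo-5-[(2-methylbut-3-yn-2-yl)oxy]phenol | Oc1cc(OC(C)(C)C#C)ccc1Br
F2 | step 11 | [2-bromo-5-[(2-methylbut-3-yn-2-yl)oxy]phenoxy]tri(propan-2-yl)silane | CC(C)[Si](Oc1cc(OC(C)(C)C#C)ccc1Br)(C(C)C)C(C)C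
F3 | step 11 | 6-bromo-2,2-dimethyl-7-(triisopropylsilyloxy)-2H-chromene | CC1(C)C=Cc2cc(Br)c(O[Si](C(C)C)(C(C)C)C(C)C)cc2O1
F4 | step 11 | [2,2-dimethyl-7-(triisopropylsilyloxy)-2H-chromen-6-yl]boronic acid | CC1(C)C=Cc2cc(B(O)O)c(O[Si](C(C)C)(C(C)C)C(C)C)cc2O1
F5 | step 8 | 4-(benzyloxy)-2-(triisopropylsilyloxy)benzaldehyde | O=Cc1ccc(OCc2ccccc2)cc1O[Si](C(C)C)(C(C)C)C(C)C
F6 | step 8 | (E)-3-[4-(benzyloxy)-2-(triisopropylsilyloxy)phenyl]-1-[2-hydroxy-3-(3-hydroxy-3-methylbutyl)-4,6-bis(triisopropylsilyloxy)phenyl]prop-2-en-1-one | CC(C)(O)CCc1c(O)c(C(=O)/C=C/c2ccc(OCc3ccccc3)cc2O[Si](C(C)C)(C(C)C)C(C)C)c(O[Si](C(C)C)(C(C)C)C(C)C)cc1O[Si](C(C)C)(C(C)C)C(C)C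
F7 | step 8 | racemic 2-[4-(benzyloxy)-2-(triisopropylsilyloxy)phenyl]-8-(3-hydroxy-3-methylbutyl)-5,7-bis(triisopropylsilyloxy)chroman-4-one | CC(C)(O)CCc1c(O[Si](C(C)C)(C(C)C)C(C)C)cc(O[Si](C(C)C)(C(C)C)C(C)C)c2c1OC(c1ccc(OCc3ccccc3)cc1O[Si](C(C)C)(C(C)C)C(C)C)CC2=O
F0 | step 10 | none | none
F8 | step 2 | 1-[2-hydroxy-4,6-bis(triisopropylsilyloxy)phenyl]ethan-1-one | CC(=O)c1c(O)cc(O[Si](C(C)C)(C(C)C)C(C)C)cc1O[Si](C(C)C)(C(C)C)C(C)C
F9 | step 2 | 1-[2-hydroxy-3-iodo-4,6-bis(triisopropylsilyloxy)phenyl]ethan-1-one | CC(=O)c1c(O)c(I)c(O[Si](C(C)C)(C(C)C)C(C)C)cc1O[Si](C(C)C)(C(C)C)C(C)C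
F10 | step 2 | 1-[2-hydroxy-3-(3-hydroxy-3-methylbut-1-yn-1-yl)-4,6-bis(triisopropylsilyloxy)phenyl]ethan-1-one | CC(=O)c1c(O)c(C#CC(C)(C)O)c(O[Si](C(C)C)(C(C)C)C(C)C)cc1O[Si](C(C)C)(C(C)C)C(C)C
A1 | alternative 1 | (2S)-2-[7-(allyloxy)-2,2-dimethyl-2H-chromen-6-yl]-5-(4-methylphenylsulfinyl)-2,3-dihydro-4H-pyran-4-one (sulfur configuration open) | Cc1ccc(cc1)S(=O)C1=CO[C@H](c2cc3c(cc2OCC=C)OC(C)(C)C=C3)CC1=O
A2 | alternative 1 | 1-methoxy-7-methyl-7-(triethylsilyloxy)-1,3-bis(trimethylsilyloxy)octa-1,3-diene | COC(O[Si](C)(C)C)=CC(O[Si](C)(C)C)=CCCC(C)(C)O[Si](CC)(CC)CC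
A3 | alternative 1 | (2S)-2-[7-(allyloxy)-2,2-dimethyl-2H-chromen-6-yl]-5,7-dihydroxy-8-[3-methyl-3-(triethylsilyloxy)butyl]chroman-4-one | CC(C)(O[Si](CC)(CC)CC)CCc1c(O)cc(O)c2c1O[C@H](c1cc3c(cc1OCC=C)OC(C)(C)C=C3)CC2=O
A4 | alternative 2 | 4-[3-(1-ethoxyethenyl)-2-{[(1S)-1-[7-(methoxymethoxy)-2,2-dimethyl-2H-chromen-6-yl]prop-2-en-1-yl]oxy}-4,6-bis(methoxymethoxy)phenyl]-2-methylbutan-2-ol | CC(C)(O)CCc1c(OCOC)cc(OCOC)c(C(=C)OCC)c1O[C@@H](C=C)c1cc2c(cc1OCOC)OC(C)(C)C=C2
A5 | alternative 2 | 4-[(2S)-4-ethoxy-5,7-bis(methoxymethoxy)-2-[7-(methoxymethoxy)-2,2-dimethyl-2H-chromen-6-yl]-2H-chromen-8-yl]-2-methylbutan-2-ol | CC(C)(O)CCc1c(OCOC)cc(OCOC)c2c1O[C@H](c1cc3c(cc1OCOC)OC(C)(C)C=C3)C=C2OCC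
A6 | alternative 3 | 4,6-bis(allyloxy)-2-hydroxy-3-(3-hydroxy-3-methylbutyl)benzaldehyde | CC(C)(O)CCc1c(OCC=C)cc(OCC=C)c(C=O)c1O
A7 | alternative 3 | 6-ethenyl-2,2-dimethyl-2H-chromen-7-ol | C=Cc1cc2c(cc1O)OC(C)(C)C=C2
A8 | alternative 3 | 4-[(2S,4S)-5,7-bis(allyloxy)-2-(7-hydroxy-2,2-dimethyl-2H-chromen-6-yl)-4-methoxychroman-8-yl]-2-methylbutan-2-ol | CC(C)(O)CCc1c(OCC=C)cc(OCC=C)c2c1O[C@H](c1cc3c(cc1O)OC(C)(C)C=C3)C[C@@H]2OC
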